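Two flasks hold the same amount of starting complex, and alpha gets twice the incoming ligand of eta. How far does each get?

in all of them: starting complex 0.40 M; time 5.0 h
- eta: incoming ligand 0.800 M
- alpha: incoming ligand 1.60 M

1. part of the starting complex that has reacted at the end, eta
2. part of the starting complex that has reacted at the end, alpha
3. what raising the concentration of incoming ligand from its lowest to its highest value here does to the part of the starting complex that has reacted (changes below 5 percentage points count as none) (it rises / it falls / no change)

    starting complex + incoming ligand ⇌ leaving ligand + complex with one exchanged (K1 = 0.36, k1 = 0.43 M⁻¹ h⁻¹)
    complex with one exchanged + incoming ligand ⇌ leaving ligand + complex with two exchanged (K2 = 0.16, k2 = 0.057 M⁻¹ h⁻¹)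
    complex with two exchanged + incoming ligand ⇌ leaving ligand + complex with three exchanged (K3 = 0.59, k3 = 0.33 M⁻¹ h⁻¹)
    leaving ligand + starting complex ⇌ idle adduct, settled at all times (K4 = 3.2 M⁻¹)
    starting complex ⇌ dormant form (K5 = 0.41, k5 = 0.45 h⁻¹)
    leaving ligand + starting complex → side product (k6 = 2.3 M⁻¹ h⁻¹)

Follow one molecule of starting complex. When incoming ligand replaces a ligand on it, it becomes complex with one exchanged and frees a leaving ligand, and that ligand reaches a fork. It can fall back onto a complex with one exchanged, which undoes the swap, or it can attack a second starting complex and make side product, so two starting complexes are lost. The two ways are equally likely when complex with one exchanged stands at 1.93 times starting complex; call this the even-odds ratio.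

The ratio starts from nothing and climbs, so I take even odds for the whole run: one starting complex lost per release on average. Holding incoming ligand at its charge makes the loss pseudo-first-order. In eta, the ligand going on must balance the ligand used, which puts free leaving ligand near 0.0748 M. Dormant form balances quickly, with a relaxation half-life of 0.448 h, and idle adduct is kept at balance, so 60.6% of the pool of these three stays free. The pool then decays at 0.209 h⁻¹, and eta reaches 78.6%.

In alpha, free leaving ligand doubles to 0.150 M, and idle adduct holds more of the pool, leaving a smaller free share of 52.9%. The decay constant therefore grows by a factor of 1.75, to 0.364 h⁻¹. Alpha reaches 91.4%, so the verdict is it rises.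

The forecast gave 81% (76% to 86%) for eta, above my figure, and 88% (83% to 92%) for alpha, below mine, and said it rises: doubling the incoming ligand speeds the first exchange, “but the extra leaving ligand pushes it back”.

The simulation gives 80.4% for eta and 88.9% for alpha: it rises, by 8.5 percentage points.

At 5.00 h, eta shows complex with one exchanged at 1.92 times starting complex, close to the even-odds ratio, and free leaving ligand at 0.0844 M. Now read eta earlier, at 3.0 h. There the ratio is 1.28, below even odds, so a freed ligand has still been more likely to go on than to fall back. The same reckoning gives 67.6% for that time, and the flask stands ahead of it, at 72.7%.

(All constants come from no measurement; what happens was integrated by code.)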